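**Plan**
1. Retrosynthetic cuts: the C2–O angelate ester; the C5–O ether together with the C4–OH (both traced to a 4α,5α-epoxide of a Δ4 alkene opened by the 11-OH); the C1–C2 bond of ring A (a 1,3-shift back to a 2-oxy-1-methylcyclopropane C2–C3–C4 on C-5 of a cycloheptene, i.e. an isopropenyl diene plus one C–O carbon); then C4–C5 (Suzuki), C10–CH3 (cuprate), C11–CH3 and C11–O (enolate chemistry), C7–C11 (radical cyclisation).
2. Forward order of rings: the seven-membered ring is bought (cyclohepta-1,3-diene); the lactone ring follows, carried as an ethyl lactol ether; then the cyclopropane; ring A by 3→5 ring expansion; the tetrahydrofuran ring last.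
3. Enabling feature: in ring A the C-2 carbinol sits between C-1 and C-3, and C-4/C-5 (the later tertiary alcohol and ether carbon) can be left as a C4=C5 double bond. Ring A is thus a cyclopent-3-en-1-ol, the product type of a 2-vinylcyclopropanolate in which the C5=C1 bond of the seven-membered ring is the vinyl group and the C-2 oxygen is the accelerating group.
4. Stereochemistry: C-8 from catalytic desymmetrisation of a meso endoperoxide (Kornblum–DeLaMare); the rest by relay: C-7 (tethered radical cyclisation, cis), C-10 (cuprate anti to the lactol ring), C-1/C-2 (ring expansion), C-11 (methyl enters trans to C-6), C-4/C-5 (2α-OH-directed epoxidation, SN2 opening by 11-OH).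

Key step: step 10

Remark: guaiane numbering of the target is used for positions (ring A = C-1 to C-5; seven-membered ring = C-1, C-5 to C-10; lactone = C-7, C-8, O, C-12, C-11); α is the face of H-7.
Remark: centres that are destroyed later (the acetal carbon C-12 in 5–20, the cyclopropane carbons in 16 and 17) should form as mixtures and are written without configuration.

Step 1
Reactants: 1 cyclohepta-1,3-diene
Product: 2 6,7-dioxabicyclo[3.2.2]non-8-ene
Conditions: O2, tetraphenylporphyrin (cat.), hν, CH2Cl2, 0 °C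
Reagents that add atoms: dioxygen O=O
Why: [4+2] cycloaddition of singlet oxygen to the cyclic 1,3-diene should give the meso endoperoxide that carries the future C-5 carbonyl oxygen and the C-8 oxygen.

Step 2
Reactants: 2 6,7-dioxabicyclo[3.2.2]non-8-ene
Product: 3 (R)-4-hydroxycyclohept-2-en-1-one
Conditions: chiral 6′-hydroxy cinchona alkaloid base (10 mol%; pseudoenantiomer chosen for the R product), CH2Cl2, 23 °C
Reagents that add atoms: none
Why: Kornblum–DeLaMare rearrangement under chiral-base catalysis, in which removal of one of the two enantiotopic bridgehead hydrogens with O–O cleavage should set C-8 (R), the only centre not set by relay.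

Step 3
Reactants: 3 (R)-4-hydroxycyclohept-2-en-1-one; 4 ethyl vinyl ether
Product: 5 (4R)-4-(2-bromo-1-ethoxyethoxy)cyclohept-2-en-1-one
Conditions: NBS, CH2Cl2, −40 → 0 °C
Reagents that add atoms: N-bromosuccinimide O=C1CCC(=O)N1Br
Why: bromoetherification of the enol ether (Ueno–Stork acetal formation), in which the C-8 hydroxyl traps the α-bromo oxocarbenium ion; the new acetal centre needs no control because it becomes the lactone carbonyl in step 12.

Step 4
Reactants: 5 (4R)-4-(2-bromo-1-ethoxyethoxy)cyclohept-2-en-1-one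
Product: 7 {[(5R)-5-(2-bromo-1-ethoxyethoxy)cyclohepta-1,6-dien-1-yl]oxy}trimethylsilane, via lithium dienolate 6 (not isolated)
Conditions: LDA, TMSCl, THF, −78 °C
Reagents that add atoms: chlorotrimethylsilane C[Si](C)(C)Cl
Why: kinetic α′-deprotonation of the enone (cross-conjugated dienolate) with in situ O-silylation; C-1 is the only α′ position, so the place of the second enone is fixed here.

Step 5
Reactants: 7 {[(5R)-5-(2-bromo-1-ethoxyethoxy)cyclohepta-1,6-dien-1-yl]oxy}trimethylsilane
Product: 8 (4R)-4-(2-bromo-1-ethoxyethoxy)cyclohepta-2,6-dien-1-one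
Conditions: Pd(OAc)2 (1.05 equiv), MeCN, 23 °C
Reagents that add atoms: none
Why: Saegusa–Ito dehydrosilylation (oxa-π-allylpalladium, β-hydride elimination) should give the cross-conjugated dienone under neutral conditions, which avoids vinylogous β-elimination of the 4-alkoxy group.

Step 6
Reactants: 8 (4R)-4-(2-bromo-1-ethoxyethoxy)cyclohepta-2,6-dien-1-one
Product: 9 (3aS,8aR)-2-ethoxy-2,3,3a,4,8,8a-hexahydro-5H-cyclohepta[b]furan-5-one
Conditions: Bu3SnH (slow addition), AIBN (cat.), PhH, 80 °C
Reagents that add atoms: none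
Why: Ueno–Stork radical cyclisation, in which the primary radical adds 5-exo-trig to the enone β-carbon next to the tethering oxygen (C-7) and the two-atom tether from O-8 forces the cis ring fusion; the C1=C10 enone is left for step 7.

Step 7
Reactants: 9 (3aS,8aR)-2-ethoxy-2,3,3a,4,8,8a-hexahydro-5H-cyclohepta[b]furan-5-one
Product: 11 (3aR,7R,8aR)-2-ethoxy-7-methyl-3,3a,4,7,8,8a-hexahydro-2H-cyclohepta[b]furan-5-yl trifluoromethanesulfonate, via lithium enolate 10 (not isolated)
Conditions: Me2CuLi (from MeLi, CuI), Et2O, −78 °C; then PhNTf2, THF, −78 → 0 °C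
Reagents that add atoms: lithium dimethylcuprate [Li+].C[Cu-]C; N-phenylbis(trifluoromethanesulfonimide) O=S(=O)(N(c1ccccc1)S(=O)(=O)C(F)(F)F)C(F)(F)F
Why: Gilman conjugate addition followed by O-triflation of the regiodefined enolate; methyl should add to C-10 on the α face, anti to the cis-fused lactol ring on the β face (trans-3,5 pattern of 5-substituted cycloalkenones), and the enolate can only give the C5=C1 enol triflate.

Step 8
Reactants: 11 (3aR,7R,8aR)-2-ethoxy-7-methyl-3,3a,4,7,8,8a-hexahydro-2H-cyclohepta[b]furan-5-yl trifluoromethanesulfonate; 12 isopropenylboronic acid pinacol ester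
Product: 13 (3aR,7R,8aR)-2-ethoxy-7-methyl-5-(prop-1-en-2-yl)-3,3a,4,7,8,8a-hexahydro-2H-cyclohepta[b]furan
Conditions: Pd(dppf)Cl2 (5 mol%), K3PO4, dioxane–H2O, 60 °C
Reagents that add atoms: none
Why: Suzuki–Miyaura coupling of the enol triflate installs C-3, C-4 and C-15 and completes the 1,3-diene C3=C4–C5=C1 without touching a stereocentre.

Step 9
Reactants: 13 (3aR,7R,8aR)-2-ethoxy-7-methyl-5-(prop-1-en-2-yl)-3,3a,4,7,8,8a-hexahydro-2H-cyclohepta[b]furan; 14 2-chloroethyl chloromethyl ether
Product: 16 (3aR,7R,8aR)-5-[2-(2-chloroethoxy)-1-methylcyclopropyl]-2-ethoxy-7-methyl-3,3a,4,7,8,8a-hexahydro-2H-cyclohepta[b]furan, via lithium carbenoid 15 (not isolated)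
Conditions: LiTMP (slow addition), Et2O, −20 → 23 °C
Reagents that add atoms: none
Why: cyclopropanation of a 1,3-diene by an α-chloro-α-alkoxy lithium carbenoid (α-deprotonation of the chloromethyl ether by the non-nucleophilic amide) should occur mainly at the less hindered 1,1-disubstituted double bond; any regio- or stereoisomeric 2-vinylcyclopropyl ether leads to the same product in step 10.

Step 10
Reactants: 16 (3aR,7R,8aR)-5-[2-(2-chloroethoxy)-1-methylcyclopropyl]-2-ethoxy-7-methyl-3,3a,4,7,8,8a-hexahydro-2H-cyclohepta[b]furan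
Product: 19 (1αH,7αH,8αH,10βH)-12-ethoxy-8β,12-epoxy-13-norguai-4-en-2α-ol, via lithium cyclopropanolate 17 (not isolated), via lithium cyclopentenolate 18 (not isolated)
Conditions: n-BuLi (3.5 equiv), THF–HMPA, 0 → 23 °C; aq. NH4Cl
Reagents that add atoms: none
Why: Excess n-BuLi dehydrochlorinates the β-chloroethyl ether and then expels the alkoxide from the resulting vinyl ether (acetylene is lost), unmasking lithium 2-vinylcyclopropanolate 17; the oxyanion weakens the C2–C4 bond, which breaks and re-forms as C2–C1 at the far end of the C4–C5–C1 allyl unit, a net 1,3-shift that enlarges the three-membered ring (C-2, C-3, C-4) by C-5 and C-1 to ring A. The closest known reaction type is the alkoxy-accelerated vinylcyclopropane–cyclopentene rearrangement of 2-vinylcyclopropanolates made from 1,3-dienes and an alkoxycarbenoid (a [4+1] cyclopentenol annulation), which runs at room temperature in THF–HMPA. Ring A closes by attack of the allyl terminus C-1 on the carbonyl-like C-2 (5-exo-trig at C=O in the stepwise picture, a suprafacial 1,3-shift in the concerted one). C-1 should be set by bond formation on the β face, anti to the adjacent 10α-methyl group, and C-2 by the oxygen taking the position trans to the C1–C10 branch (the preferred trans-2-alkylcyclopent-3-enolate), which is 1α-H/2α-O as in the target; the cyclopropane centres of 16 are erased, so its isomer mixture converges. The step needs cleavage of C2–C4 rather than C2–C3 or C3–C4, secured by the alkoxide on C-2 and the allylic stabilisation at C-4, and it needs a substrate without electrophilic carbonyl groups, which is why the lactone is carried as its ethyl lactol ether.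

Step 11
Reactants: 19 (1αH,7αH,8αH,10βH)-12-ethoxy-8β,12-epoxy-13-norguai-4-en-2α-ol
Product: 20 2α-(tert-butyldiphenylsilyloxy)-12-ethoxy-8β,12-epoxy-13-norguai-4-ene
Conditions: TBDPSCl, imidazole, DMF, 23 °C
Reagents that add atoms: tert-butyl(chloro)diphenylsilane CC(C)(C)[Si](Cl)(c1ccccc1)c1ccccc1
Why: standard silylation of the secondary alcohol; the acid-stable TBDPS group is chosen to survive the Jones oxidation.

Step 12
Reactants: 20 2α-(tert-butyldiphenylsilyloxy)-12-ethoxy-8β,12-epoxy-13-norguai-4-ene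
Product: 21 2α-(tert-butyldiphenylsilyloxy)-13-norguai-4-en-12,8β-olide
Conditions: CrO3, H2SO4, H2O (Jones reagent), acetone, 0 °C
Reagents that add atoms: water O
Why: Jones oxidation of a 2-alkoxytetrahydrofuran (acid hydrolysis to the lactol, then Cr(VI) oxidation) should give the cis-fused γ-lactone in one operation, the usual follow-up of a bromoacetal radical cyclisation.

Step 13
Reactants: 21 2α-(tert-butyldiphenylsilyloxy)-13-norguai-4-en-12,8β-olide
Product: 23 (11R)-2α-(tert-butyldiphenylsilyloxy)-11-hydroxy-13-norguai-4-en-12,8β-olide, via lithium lactone enolate 22 (not isolated)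
Conditions: LDA, THF, −78 °C; 2-(phenylsulfonyl)-3-phenyloxaziridine, −78 °C
Reagents that add atoms: 2-(phenylsulfonyl)-3-phenyloxaziridine O=S(=O)(N1OC1c1ccccc1)c1ccccc1
Why: electrophilic hydroxylation of the lactone enolate with an N-sulfonyloxaziridine (Davis oxidation); oxygen should enter trans to C-6, which is acceptable because the next bond formed at C-11 comes from the same face and turns the centre over.

Step 14
Reactants: 23 (11R)-2α-(tert-butyldiphenylsilyloxy)-11-hydroxy-13-norguai-4-en-12,8β-olide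
Product: 24 (11R)-11-(tert-butyldimethylsilyloxy)-2α-(tert-butyldiphenylsilyloxy)-13-norguai-4-en-12,8β-olide
Conditions: TBSOTf, 2,6-lutidine, CH2Cl2, −78 → 0 °C
Reagents that add atoms: tert-butyldimethylsilyl trifluoromethanesulfonate CC(C)(C)[Si](C)(C)OS(=O)(=O)C(F)(F)F
Why: silylation with the silyl triflate protects the α-hydroxyl and gives an α-silyloxy lactone that can be enolised.

Step 15
Reactants: 24 (11R)-11-(tert-butyldimethylsilyloxy)-2α-(tert-butyldiphenylsilyloxy)-13-norguai-4-en-12,8β-olide
Product: 26 (11S)-11-(tert-butyldimethylsilyloxy)-2α-(tert-butyldiphenylsilyloxy)guai-4-en-12,8β-olide, via lithium silyloxy enolate 25 (not isolated)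
Conditions: LDA, THF–DMPU, −78 °C; MeI, −78 → −40 °C
Reagents that add atoms: iodomethane CI
Why: enolate alkylation, with methyl entering trans to C-6 (anti to the β-substituent, the usual sense for butyrolactone enolates), so that the C-11 oxygen ends cis to C-6, the face from which it can later reach C-5.

Step 16
Reactants: 26 (11S)-11-(tert-butyldimethylsilyloxy)-2α-(tert-butyldiphenylsilyloxy)guai-4-en-12,8β-olide
Product: 27 (11S)-2α,11-dihydroxyguai-4-en-12,8β-olide
Conditions: TBAF, THF, 0 → 23 °C
Reagents that add atoms: none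
Why: fluoride-mediated desilylation should free the 2α- and 11-hydroxyl groups without touching the lactone or the alkene.

Step 17
Reactants: 27 (11S)-2α,11-dihydroxyguai-4-en-12,8β-olide
Product: 29 2α,4α-dihydroxy-5β,11-epoxyguaian-12,8β-olide, via 4α,5α-epoxide 28 (not isolated)
Conditions: VO(acac)2 (5 mol%), t-BuOOH, CH2Cl2, 0 → 23 °C; then CSA (10 mol%)
Reagents that add atoms: tert-butyl hydroperoxide CC(C)(C)OO
Why: hydroxyl-directed vanadium-catalysed epoxidation (the homoallylic 2α-OH delivers the oxidant to the α face of the tetrasubstituted alkene) followed by acid-catalysed 5-exo epoxide opening at C-5 by the 11-OH with inversion should give the 5β-ether and the 4α-tertiary alcohol.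

Step 18
Reactants: 29 2α,4α-dihydroxy-5β,11-epoxyguaian-12,8β-olide; 30 angelic acid
Product: 32 2α-angeloyloxy-4α-hydroxy-5β,11-epoxyguaian-12,8β-olide (target), via mixed anhydride 31 (not isolated)
Conditions: 30, 2,4,6-trichlorobenzoyl chloride, Et3N, PhMe, 23 °C; then 29, PhMe, 80 °C (no DMAP)
Reagents that add atoms: none
Why: Yamaguchi esterification through the mixed anhydride, run without DMAP to avoid Z→E isomerisation to the tiglate; the secondary 2α-alcohol should react in preference to the hindered tertiary 4-alcohol.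

**Compound list**
1 | cyclohepta-1,3-diene | C1=CC=CCCC1 | starting material
2 | 6,7-dioxabicyclo[3.2.2]non-8-ene (meso endoperoxide) | C1CCC2C=CC1OO2 | intermediate
3 | (R)-4-hydroxycyclohept-2-en-1-one | O=C1C=C[C@@H](CCC1)O | intermediate
4 | ethyl vinyl ether | C=COCC | starting material
5 | (4R)-4-(2-bromo-1-ethoxyethoxy)cyclohept-2-en-1-one (acetal epimers) | O=C1C=C[C@@H](CCC1)OC(OCC)CBr | intermediate
6 | lithium (5R)-5-(2-bromo-1-ethoxyethoxy)cyclohepta-1,6-dien-1-olate (not isolated) | [Li+].[O-]C1=CCC[C@@H](OC(OCC)CBr)C=C1 | intermediate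
7 | {[(5R)-5-(2-bromo-1-ethoxyethoxy)cyclohepta-1,6-dien-1-yl]oxy}trimethylsilane | C[Si](C)(C)OC1=CCC[C@@H](OC(OCC)CBr)C=C1 | intermediate
8 | (4R)-4-(2-bromo-1-ethoxyethoxy)cyclohepta-2,6-dien-1-one | O=C1C=C[C@@H](CC=C1)OC(OCC)CBr | intermediate
9 | (3aS,8aR)-2-ethoxy-2,3,3a,4,8,8a-hexahydro-5H-cyclohepta[b]furan-5-one (cis-fused lactol ether enone) | O=C1C[C@H]2[C@@H](CC=C1)OC(OCC)C2 | intermediate
10 | lithium (3aR,7R,8aR)-2-ethoxy-7-methyl-3,3a,4,7,8,8a-hexahydro-2H-cyclohepta[b]furan-5-olate (not isolated) | [Li+].[O-]C1=C[C@H](C)C[C@H]2OC(OCC)C[C@H]2C1 | intermediate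
11 | (3aR,7R,8aR)-2-ethoxy-7-methyl-3,3a,4,7,8,8a-hexahydro-2H-cyclohepta[b]furan-5-yl trifluoromethanesulfonate | O=S(=O)(OC1=C[C@H](C)C[C@H]2OC(OCC)C[C@H]2C1)C(F)(F)F | intermediate
12 | isopropenylboronic acid pinacol ester | CC(=C)B1OC(C)(C)C(C)(C)O1 | starting material
13 | (3aR,7R,8aR)-2-ethoxy-7-methyl-5-(prop-1-en-2-yl)-3,3a,4,7,8,8a-hexahydro-2H-cyclohepta[b]furan | C=C(C)C1=C[C@H](C)C[C@H]2OC(OCC)C[C@H]2C1 | intermediate
14 | 2-chloroethyl chloromethyl ether | ClCCOCCl | starting material
15 | chloro(2-chloroethoxy)methyllithium (carbenoid, not isolated) | [Li]C(Cl)OCCCl | intermediate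
16 | (3aR,7R,8aR)-5-[2-(2-chloroethoxy)-1-methylcyclopropyl]-2-ethoxy-7-methyl-3,3a,4,7,8,8a-hexahydro-2H-cyclohepta[b]furan (cyclopropane isomers) | ClCCOC1CC1(C)C1=C[C@H](C)C[C@H]2OC(OCC)C[C@H]2C1 | intermediate
17 | lithium 2-[(3aR,7R,8aR)-2-ethoxy-7-methyl-3,3a,4,7,8,8a-hexahydro-2H-cyclohepta[b]furan-5-yl]-2-methylcyclopropan-1-olate (not isolated) | [Li+].[O-]C1CC1(C)C1=C[C@H](C)C[C@H]2OC(OCC)C[C@H]2C1 | intermediate
18 | lithium alkoxide of 19 (not isolated) | [Li+].[O-][C@H]1CC(C)=C2C[C@@H]3CC(OCC)O[C@@H]3C[C@@H](C)[C@H]12 | intermediate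
19 | (1αH,7αH,8αH,10βH)-12-ethoxy-8β,12-epoxy-13-norguai-4-en-2α-ol | O[C@H]1CC(C)=C2C[C@@H]3CC(OCC)O[C@@H]3C[C@@H](C)[C@H]12 | intermediate
20 | 2α-(tert-butyldiphenylsilyloxy)-12-ethoxy-8β,12-epoxy-13-norguai-4-ene | CC(C)(C)[Si](c1ccccc1)(c1ccccc1)O[C@H]1CC(C)=C2C[C@@H]3CC(OCC)O[C@@H]3C[C@@H](C)[C@H]12 | intermediate
21 | 2α-(tert-butyldiphenylsilyloxy)-13-norguai-4-en-12,8β-olide (cis-fused lactone) | CC(C)(C)[Si](c1ccccc1)(c1ccccc1)O[C@H]1CC(C)=C2C[C@@H]3CC(=O)O[C@@H]3C[C@@H](C)[C@H]12 | intermediate
22 | lithium enolate of 21 (not isolated) | CC(C)(C)[Si](c1ccccc1)(c1ccccc1)O[C@H]1CC(C)=C2C[C@@H]3C=C([O-])O[C@@H]3C[C@@H](C)[C@H]12.[Li+] | intermediate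
23 | (11R)-2α-(tert-butyldiphenylsilyloxy)-11-hydroxy-13-norguai-4-en-12,8β-olide (11-OH cis to H-7) | CC(C)(C)[Si](c1ccccc1)(c1ccccc1)O[C@H]1CC(C)=C2C[C@@H]3[C@@H](O)C(=O)O[C@@H]3C[C@@H](C)[C@H]12 | intermediate
24 | (11R)-11-(tert-butyldimethylsilyloxy)-2α-(tert-butyldiphenylsilyloxy)-13-norguai-4-en-12,8β-olide | CC(C)(C)[Si](c1ccccc1)(c1ccccc1)O[C@H]1CC(C)=C2C[C@@H]3[C@@H](O[Si](C)(C)C(C)(C)C)C(=O)O[C@@H]3C[C@@H](C)[C@H]12 | intermediate
25 | lithium enolate of 24 (not isolated) | CC(C)(C)[Si](c1ccccc1)(c1ccccc1)O[C@H]1CC(C)=C2C[C@@H]3C(O[Si](C)(C)C(C)(C)C)=C([O-])O[C@@H]3C[C@@H](C)[C@H]12.[Li+] | intermediate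
26 | (11S)-11-(tert-butyldimethylsilyloxy)-2α-(tert-butyldiphenylsilyloxy)guai-4-en-12,8β-olide (11-O cis to C-6) | CC(C)(C)[Si](c1ccccc1)(c1ccccc1)O[C@H]1CC(C)=C2C[C@@H]3[C@](C)(O[Si](C)(C)C(C)(C)C)C(=O)O[C@@H]3C[C@@H](C)[C@H]12 | intermediate
27 | (11S)-2α,11-dihydroxyguai-4-en-12,8β-olide | O[C@H]1CC(C)=C2C[C@@H]3[C@](C)(O)C(=O)O[C@@H]3C[C@@H](C)[C@H]12 | intermediate
28 | 4α,5α-epoxy-2α,11-dihydroxyguaian-12,8β-olide (not isolated) | O[C@H]1C[C@@]2(C)O[C@]23C[C@@H]4[C@](C)(O)C(=O)O[C@@H]4C[C@@H](C)[C@H]13 | intermediate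
29 | 2α,4α-dihydroxy-5β,11-epoxyguaian-12,8β-olide | O[C@H]1C[C@@](C)(O)[C@@]23C[C@H]4[C@@H](C[C@@H](C)[C@H]12)OC(=O)[C@@]4(C)O3 | intermediate
30 | angelic acid, (Z)-2-methylbut-2-enoic acid | C/C=C(/C)C(=O)O | starting material
31 | angelic 2,4,6-trichlorobenzoic anhydride (not isolated) | C/C=C(/C)C(=O)OC(=O)c1c(Cl)cc(Cl)cc1Cl | intermediate
32 | (1R,2S,4R,5R,7S,8R,10R,11S)-4-hydroxy-5,11-epoxyguaian-12,8-olid-2-yl (Z)-2-methylbut-2-enoate, CNP0293659.1 | C/C=C(/C)C(=O)O[C@H]1C[C@@](C)(O)[C@@]23C[C@H]4[C@@H](C[C@@H](C)[C@H]12)OC(=O)[C@@]4(C)O3 | target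

Total step count: 18. Longest linear sequence: 18 steps (1 → 32).

**Steps most likely to fail**

Step 10. The unmasked lithium cyclopropanolate may open to the homoenolate or β,γ-unsaturated aldehyde and be consumed by protonation or aldol-type side reactions instead of reclosing, or it may reclose with poor facial control at C-1. The fallback is a neutral, thermal ring expansion. It sets out from diene 13, which would be cyclopropanated with the benzyloxy carbenoid from benzyl chloromethyl ether and LiTMP to the benzyl cyclopropyl ether F1. Heating F1 (flash vacuum pyrolysis or sealed tube, about 250–300 °C) should bring about the diradical vinylcyclopropane–cyclopentene rearrangement, the 2-alkoxy group lowering the barrier and directing cleavage of the same C2–C4 bond, to give the cyclopentenyl benzyl ether F2. Debenzylation with lithium in liquid ammonia/THF at −78 °C (the isolated tetrasubstituted alkene and the acetal should be inert) returns to the route at 19.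

Step 5. The 4-alkoxy group may be lost from the cross-conjugated dienone by vinylogous β-elimination (aromatisation towards tropone) during the oxidation or work-up. The fallback changes the order of events. It sets out from bromoacetal 5, which would undergo the radical cyclisation first (Bu3SnH, AIBN, PhH, 80 °C) to the saturated cis-fused bicyclic ketone F3. Kinetic enolisation on the C-1 side, away from the ring fusion (LDA, TMSCl, −78 °C), should give the silyl enol ether F4, and Saegusa–Ito oxidation (Pd(OAc)2, MeCN) returns to the route at 9.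

Step 17. Epoxidation may occur on the β face, or the tetrasubstituted epoxide may rearrange or eliminate under acid before the 11-hydroxyl attacks. The fallback is a halo-etherification. It sets out from diol 27, which with NBS in MeCN at 0 °C should give the 4α-bromo-5β,11-ether F5, because bromonium formation is reversible and only the α-bromonium ion can be opened at C-5 by the 11-OH from the β face. Silver-assisted hydrolysis of F5 (AgOTf, aqueous acetone), with the neighbouring ether oxygen covering the β face of the C-4 cation, should replace bromide by hydroxyl with retention and return to the route at 29.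

**Further compounds**
F1 | step 10 | (3aR,7R,8aR)-5-[2-(benzyloxy)-1-methylcyclopropyl]-2-ethoxy-7-methyl-3,3a,4,7,8,8a-hexahydro-2H-cyclohepta[b]furan | C(OC1CC1(C)C1=C[C@H](C)C[C@H]2OC(OCC)C[C@H]2C1)c1ccccc1
F2 | step 10 | 2α-benzyloxy-12-ethoxy-8β,12-epoxy-13-norguai-4-ene | C(O[C@H]1CC(C)=C2C[C@@H]3CC(OCC)O[C@@H]3C[C@@H](C)[C@H]12)c1ccccc1
F3 | step 5 | (3aS,8aR)-2-ethoxyoctahydro-5H-cyclohepta[b]furan-5-one | O=C1C[C@H]2[C@@H](CCC1)OC(OCC)C2
F4 | step 5 | {[(3aR,8aR)-2-ethoxy-3,3a,4,7,8,8a-hexahydro-2H-cyclohepta[b]furan-5-yl]oxy}trimethylsilane | C[Si](C)(C)OC1=CCC[C@H]2OC(OCC)C[C@H]2C1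
F5 | step 17 | 4α-bromo-2α-hydroxy-5β,11-epoxyguaian-12,8β-olide | O[C@H]1C[C@@](C)(Br)[C@@]23C[C@H]4[C@@H](C[C@@H](C)[C@H]12)OC(=O)[C@@]4(C)O3
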